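Time was what I tried to take out of this question, since two flasks that stop at different moments can still be asked for one excess.

in all of them: left-handed substrate 0.20 M; right-handed substrate 0.20 M; added ligand 1.2 mM; impurity 0.31 mM

|  | reagent | free catalyst | remark | time |
|---|---|---|---|---|
| dawn | 4 equiv | 0.17 mol% | run made earlier |  |
| autumn | 4 equiv | 0.27 mol% | run made earlier |  |
| midnight | 4 equiv | 0.43 mol% | run made earlier |  |
| oak | 4.00 equiv | 0.5 mol% |  | 40 min |
| maple | 4.00 equiv | 0.15 mol% |  | 40 min |

| run | time / min | left-handed product / % | right-handed product / % |
|---|---|---|---|
| dawn | 8.00 | 1.3 | 0.1 |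
| dawn | 15.0 | 1.9 | 0.2 |
| dawn | 25.0 | 2.5 | 0.2 |
| dawn | 30.0 | 2.1 | 0.5 |
| dawn | 40.0 | 2.8 | 0.3 |
| autumn | 8.00 | 8.5 | 0.4 |
| autumn | 15.0 | 12.2 | 0 |
| autumn | 25.0 | 15.9 | 0.3 |
| autumn | 30.0 | 16.2 | 0 |
| autumn | 40.0 | 17.8 | 0 |
| midnight | 8.00 | 19.4 | 0 |
| midnight | 15.0 | 27.5 | 0.3 |
| midnight | 25.0 | 32.7 | 0.5 |
| midnight | 30.0 | 34.5 | 0.2 |
| midnight | 40.0 | 36.6 | 0.7 |

(each reading ± 0.3 percentage points)

- free catalyst is single-handed; left-handed substrate and right-handed substrate are mirror images of each other, charged as a racemate, each of them at the stated concentration
- the numbers in the tables scatter by 0.3 percentage points (one standard deviation)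
- an excess is below zero if the other one leads

1. the flask that ends with the higher excess of left-handed product over right-handed product in the product, or "neither" when 2 percentage points or less lies between them (oak / maple / neither)
2. excess of left-handed product over right-handed product in the product at the end, oak
3. excess of left-handed product over right-handed product in the product at the end, maple

I built the flask up one process at a time. With the main step alone, free catalyst and reagent turn left-handed substrate into left-handed product and, more slowly, right-handed substrate into right-handed product. Both rates carry the same [free catalyst] and [reagent], so these cancel in their quotient, and I took [left-handed substrate] and [right-handed substrate] as staying equal, which was my assumption and not a reading. I replaced each curve of the midnight run, which made more product than dawn or autumn, by its mean: 30.1% left-handed, 0.340% right-handed. Their quotient, 88.6, is my selectivity ratio, the selectivity factor: left-handed product made per right-handed product. It gives an excess of 97.8%, though roughly, for 0.340% stands beside a scatter of 0.3 percentage points.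

Then I added catalyst death. Midnight crept from 34.5% to 36.6% between 30.0 min and 40.0 min, against 50% of left-handed substrate charged. A falling [free catalyst] lowers both rates alike, so the extent shrinks and, on that assumption, the ratio stays.

Last came a loss at the start. Dawn ended at 2.8%, autumn at 17.8%, which pointed to the impurity taking catalyst. Maple charges 0.300 mM of catalyst against 0.31 mM of impurity, and oak 1.00 mM. Maple should therefore make little product, yet at the same ratio. The right-handed means of dawn, 0.260%, and midnight lie too near the scatter to show a background, and I assumed none; that was my choice, not a reading. I expected about 97.8% in both flasks.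

The forecast said oak, with oak at 97% and maple at 20%, holding that in maple “almost only background remains”. On maple my reckoning parted from it.

The flasks gave 98.5% for oak and 98.5% for maple: neither.

    free catalyst + impurity → spent catalyst A (k = 4300 L mol⁻¹ s⁻¹)
    reagent + free catalyst → spent catalyst B (k = 0.00300 L mol⁻¹ s⁻¹)
    reagent + free catalyst + left-handed substrate → free catalyst + left-handed product (k = 5.30 L² mol⁻² s⁻¹)
    free catalyst + added ligand ⇌ idle complex, settled at all times (K = 720 L mol⁻¹)
    reagent + free catalyst + right-handed substrate → free catalyst + right-handed product (k = 0.0400 L² mol⁻² s⁻¹)
    left-handed substrate ⇌ right-handed substrate (k = 0.0190 s⁻¹)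

Maple had reacted 0.162% of the charge, oak 43.2%. At the ratio 88.6, maple's 0.161% of left-handed product goes with a reckoned 0.00182% of right-handed product, less than the scatter of 0.3 points. The neighbour like maple but with 0.6 mol% of catalyst ended with 51.1% of left-handed product; the ratio gives it 97.8%, and it held 98.5%.

The data stem from a simulated flask for substances that don't exist; noise was put on by code.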